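## Analysis of the target

The target (21) is two hexasubstituted benzene rings joined by one methylene group. It has no stereocentre and is achiral, so the whole problem is regiochemical.

Ring A carries, in order, a butanoyl group (C1), a methyl (C2), the bridge CH2 (C3), a methoxy (C4), a methyl (C5) and a hydroxyl (C6). Ring B is a phloroglucinol (hydroxyls at C2′, C4′, C6′) with the bridge at C1′, a methyl at C3′ and a butanoyl group at C5′.

Ring B has the pattern of 2-methylphloroglucinol (1), which can be bought. Ring A is a resorcinol whose two oxygens are differentiated (C4 ether, C6 phenol) and whose carbon substituents are all different.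

The sensitive features are:
- four electron-rich phenols, prone to air oxidation;
- the benzylic bridge between two activated rings, which strong acid can cleave by ipso protonation once both rings are free phenols, and which base can scramble through quinone methides;
- the single aryl methyl ether, which must survive Lewis acid.

Joining two preformed acylphenol halves through a one-carbon electrophile would give homo- and heterodimers side by side and would not solve the O-differentiation of ring A. The strategy rests on C4 and C6 of ring A being 1,3-related oxygens that flank the C5 methyl. They are the carbonyls of a 2-methylcyclohexane-1,3-dione, so ring A can be grown as a saturated ring on a chain already bonded to ring B. An ester at C1 then tells the two oxygens apart by hydrogen bonding and is later lost as CO2.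

## Retrosynthetic reasoning

**Acyl groups.** The two aryl–acyl bonds (ring A C1–CO and ring B C5′–CO) are cut first, giving tetraphenol 19 and butanoyl chloride 20. Once every auxiliary group is gone, each ring has exactly one unsubstituted carbon, ortho to a hydroxyl, so a double Friedel–Crafts acylation has no regiochemical choice to make. The ketones are thereby kept out of all the basic and reductive steps before. The forward reaction must acylate carbon, not oxygen, and must leave the bridge alone.

**Ring B protection.** The three ring B hydroxyls of 19 are traced back to the benzyl ethers of 18. Benzyl ethers withstand alkoxide, hydride, amide base and hot hydroxide, and hydrogenolysis removes them without touching the methyl ether or the diarylmethane.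

**C1 hydrogen and C4 ether.** The hydrogen at C1 of 18 is replaced by an ethoxycarbonyl group (16, through acid 17), and the C4 O–methyl bond is then cut to give the resorcinol ester 15. The ester is what the annulation leaves at C1, and it holds the C6 hydroxyl in a hydrogen bond so that only the C4 hydroxyl is alkylated. Forward, this is a selective O-methylation followed by saponification and decarboxylation.

**Aromaticity of ring A.** Ring A of 15 is taken back by one oxidation level to the cyclohexane-1,3-dione 14. The forward dehydrogenation has to act at the β-keto ester carbon, because the carbon between the two ketones is blocked by its methyl group.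

**Key disconnection.** Dione 14 is cut at C1–C2 and C4–C5 into the crotonate 11 and ethyl 3-oxopentanoate 12, by way of the open-chain adduct 13. These two bonds are chosen because they are the Michael and Claisen bonds of a [3+3] annulation that places both ring oxygens, both methyls, the ester and the bridge in one operation. No aromatic substitution on a crowded ring A is then needed. The forward reaction must push a conjugate addition to a trisubstituted acceptor through to the cyclized dione.

**Crotonate double bond.** The C=C of 11 is traced through mesylate 10 to the aldol 9, which is cut between the ester α-carbon and the carbinol carbon into propanoate 7 and acetaldehyde 8. The alkene geometry need not be controlled.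

**Bridge carbon.** Propanoate 7 comes from cinnamate 6 by conjugate reduction, and 6 is cut at its C=C into aldehyde 4 and triethyl phosphonoacetate 5. The future bridge carbon is thus an aldehyde, then an alkene carbon, then a CH2. It never bears a leaving group, which matters because a 2,4,6-trialkoxybenzyl halide would ionize and alkylate the free position of another ring B.

**Ring B starting material.** Aldehyde 4 is the tribenzyl ether of 3, which comes from 1 by formylation (through iminium salt 2) at one of its two equivalent free carbons.

## Alternatives that were turned down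

**Alternative 1:** Ring A stays aromatic, and its C3–C(bridge) and C2–C(methyl) bonds are assigned to the two carbons of the aryne 3,5-dimethoxy-4-methylbenzyne A2.
- Forward key step: A2 is released by fluoride-induced elimination and inserts into the C(O)–CH2 bond of the ring B β-keto sulfone A3, 2-(phenylsulfonyl)-1-[2,4,6-tris(benzyloxy)-3-methylphenyl]ethan-1-one. The sulfonyl carbanion adds to the aryne carbon remote from the flanking methoxy group, the aryl anion closes onto the ketone, and the strained alkoxide opens to the benzophenone A1, [2,4-dimethoxy-3-methyl-6-(phenylsulfonylmethyl)phenyl][2,4,6-tris(benzyloxy)-3-methylphenyl]methanone.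
- For it: it is convergent, needs no dehydrogenation, makes two adjacent C–C bonds at once, and its regiochemistry is set by the methoxy group.
- Against it: A1 is far from the target. A ketone flanked by four ortho substituents must be deoxygenated to CH2, and the sulfone removed to reveal the C2 methyl. One of two similar methyl ethers must be cleaved selectively, with no built-in handle. Both butanoyl groups are still missing. The aryl anion must also attack a carbonyl shielded by two benzyloxy groups, and simple α-arylation without insertion is the likely escape.
- Comparison: it is stronger on convergence and on keeping both rings aromatic. The chosen route offers instead an O-differentiation that comes free from ester chelation, cheap acyclic building blocks, and fewer corrective steps after the key step.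

**Alternative 2:** Ring B is the ring that is built. Its C2′–C3′ and C4′–C5′ bonds are made by a Danheiser benzannulation.
- Forward key step: the cyclobutenone A5, 4-(2,4-dimethoxy-3,6-dimethylbenzyl)-3-ethoxycyclobut-2-en-1-one, already carries ring A. Heating opens it to a vinylketene, which adds the siloxyalkyne A6, 1-(triisopropylsiloxy)prop-1-yne, in a [2+2] sense. A second four-electron opening, six-electron closure and tautomerization give the phenol A4, 3-ethoxy-2-(2,4-dimethoxy-3,6-dimethylbenzyl)-6-methyl-5-(triisopropylsiloxy)phenol.
- For it: the conditions are neutral and thermal, and the pericyclic cascade fixes the pattern of a pentasubstituted ring.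
- Against it: the key step is spent on the ring that 1 supplies ready-made. The three ring B oxygens come out differentiated although the target needs them all free, so an ethyl ether must be cleaved late. Ring A, the difficult ring, has to be made separately and arrives with two methyl ethers, one of which must still be removed selectively. A5 needs a multistep preparation that includes alkylation with an electron-rich benzylic electrophile. Both acylations remain.
- Comparison: it is as strong or stronger on mildness and regiocontrol of the key step. The chosen route is shorter from purchased ring B and solves the ring A differentiation inside the ring construction.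

**Alternative 3:** Ring A is assembled in one cycloaddition by cutting C2–C3 and C1–C6.
- Forward key step: the Brassard-type diene A8, [1,3-dimethoxy-2-methyl-5-(2,4,6-tris(benzyloxy)-3-methylphenyl)penta-1,3-dien-1-yl]oxy-trimethylsilane, carries ring B on the future bridge carbon. It adds to the ynone A9, hept-2-yn-4-one, with its nucleophilic terminus bonding to the methyl-bearing alkyne carbon. Loss of the ketene-acetal methoxy group and of silicon gives the aryl ketone A7, 1-{2-hydroxy-4-methoxy-3,6-dimethyl-5-[2,4,6-tris(benzyloxy)-3-methylbenzyl]phenyl}butan-1-one.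
- For it: it is the most direct route. A7 already has all six ring A substituents, including the butanoyl group and the correct OH/OMe pattern, and is only a hydrogenolysis and one ring B acylation from the target. On step count after the key step it is clearly stronger.
- Against it: A8 is a tetrasubstituted, hydrolytically labile diene with a bulky substituent on its reacting terminus and a methyl at C2, so the s-cis conformer is disfavoured. A9 is an internal, β-substituted ynone of modest reactivity. Making a hexasubstituted benzene by an intermolecular [4+2] addition is sterically demanding, and open-chain Mukaiyama–Michael adducts and diene decomposition are likely at the temperatures needed.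
- Comparison: the chosen route gives up about three steps to A7's directness. In return it has a base-mediated annulation with stable, storable intermediates and a thermodynamic driving force.

Key step: step 7

Remark on the chemistry: 21 has no stereocentre. The stereocentres of 9, 10, 13 and 14 and the alkene geometry of 11 are transient, are carried as mixtures, and all become trigonal by step 8.

## Route

Step 1
Reactants: 1 2-methylphloroglucinol (2-methylbenzene-1,3,5-triol)
Product: 3 2,4,6-trihydroxy-3-methylbenzaldehyde, via aryl iminium chloride 2 (not isolated)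
Conditions: POCl3, DMF, EtOAc, 0 °C → rt; then H2O, 50 °C
Reagents that add atoms: N,N-dimethylformamide, CN(C)C=O; water, O
Why: Vilsmeier–Haack formylation: the chloroiminium ion made from DMF and POCl3 attacks one of the two equivalent unsubstituted carbons of the phloroglucinol ring; iminium salt 2 deactivates the ring toward a second attack and is hydrolysed to the aldehyde on aqueous work-up.

Step 2
Reactants: 3 2,4,6-trihydroxy-3-methylbenzaldehyde
Product: 4 2,4,6-tris(benzyloxy)-3-methylbenzaldehyde
Conditions: BnBr (3.6 equiv), K2CO3, DMF, 60 °C
Reagents that add atoms: benzyl bromide, BrCc1ccccc1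
Why: Williamson ether synthesis: the formyl group lowers the nucleophilicity of the remaining ring carbon, so O-alkylation should prevail over C-benzylation; DMF and warming are needed because two of the hydroxyls are hydrogen-bonded to the aldehyde.

Step 3
Reactants: 4 2,4,6-tris(benzyloxy)-3-methylbenzaldehyde; 5 triethyl phosphonoacetate
Product: 6 ethyl (E)-3-[2,4,6-tris(benzyloxy)-3-methylphenyl]prop-2-enoate
Conditions: NaH, THF, 0 °C → reflux
Reagents that add atoms: none
Why: Horner–Wadsworth–Emmons olefination: the aldehyde is hindered but cannot enolize, and the stabilized phosphonate anion should give the (E)-cinnamate; the alkene geometry is removed in step 4.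

Step 4
Reactants: 6 ethyl (E)-3-[2,4,6-tris(benzyloxy)-3-methylphenyl]prop-2-enoate
Product: 7 ethyl 3-[2,4,6-tris(benzyloxy)-3-methylphenyl]propanoate
Conditions: NaBH4, NiCl2·6H2O (0.3 equiv), EtOH–THF, 0 °C → rt
Reagents that add atoms: none
Why: Conjugate reduction with nickel boride formed in situ from NiCl2 and NaBH4: the surface hydride saturates the styrenic C=C even though the donor-substituted ring makes it a poor Michael acceptor, while the ester and the benzyl ethers are left alone under these mild conditions.

Step 5
Reactants: 7 ethyl 3-[2,4,6-tris(benzyloxy)-3-methylphenyl]propanoate; 8 acetaldehyde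
Product: 9 ethyl 3-hydroxy-2-[2,4,6-tris(benzyloxy)-3-methylbenzyl]butanoate (mixture of diastereomers)
Conditions: LiN(iPr)2, THF, −78 °C; then MeCHO, −78 °C; AcOH quench
Reagents that add atoms: none
Why: Aldol addition of the lithium ester enolate to acetaldehyde at low temperature; the two new stereocentres are formed without control (syn and anti) and both become trigonal in step 6, so no control is needed.

Step 6
Reactants: 9 ethyl 3-hydroxy-2-[2,4,6-tris(benzyloxy)-3-methylbenzyl]butanoate
Product: 11 ethyl (E)-2-[2,4,6-tris(benzyloxy)-3-methylbenzyl]but-2-enoate, via mesylate 10 (not isolated)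
Conditions: MsCl, Et3N, CH2Cl2, 0 °C; then DBU, rt → 40 °C
Reagents that add atoms: none
Why: Mesylation followed by base-induced E1cB elimination gives the conjugated trisubstituted alkene; the isomer with the methyl group anti to the ester (E) is the more stable and should dominate, and any (Z) or deconjugated isomer enters step 7 through the same equilibria.

Step 7
Reactants: 11 ethyl (E)-2-[2,4,6-tris(benzyloxy)-3-methylbenzyl]but-2-enoate; 12 ethyl 3-oxopentanoate
Product: 14 ethyl 3,6-dimethyl-2,4-dioxo-5-[2,4,6-tris(benzyloxy)-3-methylbenzyl]cyclohexane-1-carboxylate (mixture of diastereomers and enol forms), via Michael adduct 13 (not isolated)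
Conditions: 12 (1.5 equiv), NaOEt (1.6 equiv), EtOH (concentrated), reflux; then cold dilute HCl
Reagents that add atoms: none
Why: Ethoxide deprotonates 12 at the carbon between its two carbonyls, and this doubly stabilized carbanion adds to the β-carbon of 11 (Michael addition), which makes the C1–C2 bond of ring A and gives 13 after proton transfer. In 13 the ketone is enolized toward its ethyl group, and this enolate attacks the ester that came from 11 in a 6-(enolexo)-exo-trig Claisen condensation, which makes the C4–C5 bond and closes ring A with loss of ethoxide. The closest known reaction is the Michael–Claisen annulation of β-keto esters with crotonates that gives 6-alkyl-2,4-dioxocyclohexanecarboxylates (the dihydroorsellinate synthesis); the acceptor here is slower because it is branched at its α-carbon. Every event before the last is reversible, but the last, deprotonation of the new 1,3-dione by ethoxide, is not, so the sluggish conjugate addition, retro-Michael cleavage and deconjugation of 11 are all drained toward the enolate of 14. Chemoselectivity comes from the substrate: the only other intramolecular closures open to 13 would give four-membered rings, and the donor is used in excess to offset its self-condensation. Four stereocentres (C1, C2, C3, C5) are created without any controlling element, those at C1 and C5 being epimerizable, and none is needed because all four become trigonal in step 8. The ring regiochemistry is fixed by connectivity: the β-methyl of 11 becomes the C2 methyl, its α-substituent the bridge at C3, and the ethyl group of 12 the C5 methyl.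

Step 8
Reactants: 14 ethyl 3,6-dimethyl-2,4-dioxo-5-[2,4,6-tris(benzyloxy)-3-methylbenzyl]cyclohexane-1-carboxylate
Product: 15 ethyl 2,4-dihydroxy-3,6-dimethyl-5-[2,4,6-tris(benzyloxy)-3-methylbenzyl]benzoate
Conditions: I2 (0.2 equiv), DMSO, 80 °C
Reagents that add atoms: none
Why: Iodine-catalysed dehydrogenative aromatization (halogenation–dehydrohalogenation of a 2,4-dioxocyclohexanecarboxylate): the enol of the β-keto ester is iodinated at C1, HI is lost across C1–C2 and the two remaining carbonyls enolize to the resorcinol, while DMSO reoxidizes HI to I2; iodination at the methyl-blocked C5 is unproductive but reversible.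

Step 9
Reactants: 15 ethyl 2,4-dihydroxy-3,6-dimethyl-5-[2,4,6-tris(benzyloxy)-3-methylbenzyl]benzoate
Product: 16 ethyl 2-hydroxy-4-methoxy-3,6-dimethyl-5-[2,4,6-tris(benzyloxy)-3-methylbenzyl]benzoate
Conditions: MeI (1.1 equiv), K2CO3, acetone, rt → 40 °C
Reagents that add atoms: iodomethane, CI
Why: Chelation-controlled Williamson methylation: the C6 hydroxyl is held in a hydrogen bond to the ester carbonyl and is much less nucleophilic, so one equivalent of MeI should alkylate only the C4 hydroxyl, as in the selective 4-O-methylation of orsellinate esters.

Step 10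
Reactants: 16 ethyl 2-hydroxy-4-methoxy-3,6-dimethyl-5-[2,4,6-tris(benzyloxy)-3-methylbenzyl]benzoate
Product: 18 3-methoxy-2,5-dimethyl-4-[2,4,6-tris(benzyloxy)-3-methylbenzyl]phenol, via carboxylic acid 17 (not isolated)
Conditions: KOH, DMSO–H2O, 110 °C, N2; then AcOH to pH 4–5, 100 °C
Reagents that add atoms: none
Why: Saponification of the hindered salicylate needs forcing conditions, which the benzyl ethers and the methyl ether tolerate; on mild acidification the electron-rich ortho-hydroxybenzoic acid 17 loses CO2 by ipso protonation (protodecarboxylation), leaving hydrogen at C1.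

Step 11
Reactants: 18 3-methoxy-2,5-dimethyl-4-[2,4,6-tris(benzyloxy)-3-methylbenzyl]phenol
Product: 19 2-(4-hydroxy-2-methoxy-3,6-dimethylbenzyl)-4-methylbenzene-1,3,5-triol
Conditions: H2 (1 atm), Pd/C (10 %), EtOAc–EtOH, rt
Reagents that add atoms: none
Why: Hydrogenolysis of the three benzyl ethers over Pd/C; the aryl methyl ether and the diarylmethane C–C bonds are inert, and the air-sensitive tetraphenol is taken on without purification.

Step 12
Reactants: 19 2-(4-hydroxy-2-methoxy-3,6-dimethylbenzyl)-4-methylbenzene-1,3,5-triol; 20 butanoyl chloride
Product: 21 1-{3-[(3-butanoyl-2,4,6-trihydroxy-5-methylphenyl)methyl]-6-hydroxy-4-methoxy-2,5-dimethylphenyl}butan-1-one (target)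
Conditions: 20 (2.5 equiv), AlCl3 (excess), PhNO2–CH2Cl2, 0 °C → rt; then cold aqueous HCl
Reagents that add atoms: none
Why: Double Friedel–Crafts acylation: each ring has exactly one unsubstituted carbon and each lies ortho to a hydroxyl, so both acylium attacks are regiochemically unambiguous and end as chelated ortho-hydroxy ketones; any phenol ester formed first should rearrange under AlCl3 (Fries rearrangement), and the C4 methoxy group, not being ortho to a carbonyl, should resist demethylation at room temperature.

## Compound list

1 | 2-methylphloroglucinol (2-methylbenzene-1,3,5-triol) | Cc1c(O)cc(O)cc1O | starting material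
2 | dimethyl[(2,4,6-trihydroxy-3-methylphenyl)methylidene]ammonium chloride | C[N+](C)=Cc1c(O)c(C)c(O)cc1O.[Cl-] | intermediate
3 | 2,4,6-trihydroxy-3-methylbenzaldehyde | O=Cc1c(O)c(C)c(O)cc1O | intermediate
4 | 2,4,6-tris(benzyloxy)-3-methylbenzaldehyde | O=Cc1c(OCc2ccccc2)c(C)c(OCc2ccccc2)cc1OCc1ccccc1 | intermediate
5 | triethyl phosphonoacetate | CCOC(=O)CP(=O)(OCC)OCC | starting material
6 | ethyl (E)-3-[2,4,6-tris(benzyloxy)-3-methylphenyl]prop-2-enoate | CCOC(=O)/C=C/c1c(OCc2ccccc2)c(C)c(OCc2ccccc2)cc1OCc1ccccc1 | intermediate
7 | ethyl 3-[2,4,6-tris(benzyloxy)-3-methylphenyl]propanoate | CCOC(=O)CCc1c(OCc2ccccc2)c(C)c(OCc2ccccc2)cc1OCc1ccccc1 | intermediate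
8 | acetaldehyde | CC=O | starting material
9 | ethyl 3-hydroxy-2-[2,4,6-tris(benzyloxy)-3-methylbenzyl]butanoate (diastereomer mixture) | CCOC(=O)C(Cc1c(OCc2ccccc2)c(C)c(OCc2ccccc2)cc1OCc1ccccc1)C(C)O | intermediate
10 | ethyl 3-(methylsulfonyloxy)-2-[2,4,6-tris(benzyloxy)-3-methylbenzyl]butanoate (diastereomer mixture) | CCOC(=O)C(Cc1c(OCc2ccccc2)c(C)c(OCc2ccccc2)cc1OCc1ccccc1)C(C)OS(C)(=O)=O | intermediate
11 | ethyl (E)-2-[2,4,6-tris(benzyloxy)-3-methylbenzyl]but-2-enoate | C/C=C(\Cc1c(OCc2ccccc2)c(C)c(OCc2ccccc2)cc1OCc1ccccc1)C(=O)OCC | intermediate
12 | ethyl 3-oxopentanoate | CCC(=O)CC(=O)OCC | starting material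
13 | diethyl 3-methyl-2-propanoyl-4-[2,4,6-tris(benzyloxy)-3-methylbenzyl]pentanedioate (diastereomer mixture) | CCOC(=O)C(C(=O)CC)C(C)C(Cc1c(OCc2ccccc2)c(C)c(OCc2ccccc2)cc1OCc1ccccc1)C(=O)OCC | intermediate
14 | ethyl 3,6-dimethyl-2,4-dioxo-5-[2,4,6-tris(benzyloxy)-3-methylbenzyl]cyclohexane-1-carboxylate (diastereomer and enol mixture) | CCOC(=O)C1C(C)C(Cc2c(OCc3ccccc3)c(C)c(OCc3ccccc3)cc2OCc2ccccc2)C(=O)C(C)C1=O | intermediate
15 | ethyl 2,4-dihydroxy-3,6-dimethyl-5-[2,4,6-tris(benzyloxy)-3-methylbenzyl]benzoate | CCOC(=O)c1c(C)c(Cc2c(OCc3ccccc3)c(C)c(OCc3ccccc3)cc2OCc2ccccc2)c(O)c(C)c1O | intermediate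
16 | ethyl 2-hydroxy-4-methoxy-3,6-dimethyl-5-[2,4,6-tris(benzyloxy)-3-methylbenzyl]benzoate | CCOC(=O)c1c(C)c(Cc2c(OCc3ccccc3)c(C)c(OCc3ccccc3)cc2OCc2ccccc2)c(OC)c(C)c1O | intermediate
17 | 2-hydroxy-4-methoxy-3,6-dimethyl-5-[2,4,6-tris(benzyloxy)-3-methylbenzyl]benzoic acid | OC(=O)c1c(C)c(Cc2c(OCc3ccccc3)c(C)c(OCc3ccccc3)cc2OCc2ccccc2)c(OC)c(C)c1O | intermediate
18 | 3-methoxy-2,5-dimethyl-4-[2,4,6-tris(benzyloxy)-3-methylbenzyl]phenol | Cc1cc(O)c(C)c(OC)c1Cc1c(OCc2ccccc2)c(C)c(OCc2ccccc2)cc1OCc1ccccc1 | intermediate
19 | 2-(4-hydroxy-2-methoxy-3,6-dimethylbenzyl)-4-methylbenzene-1,3,5-triol | Cc1cc(O)c(C)c(OC)c1Cc1c(O)c(C)c(O)cc1O | intermediate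
20 | butanoyl chloride | CCCC(=O)Cl | starting material
21 | 1-{3-[(3-butanoyl-2,4,6-trihydroxy-5-methylphenyl)methyl]-6-hydroxy-4-methoxy-2,5-dimethylphenyl}butan-1-one | CCCC(=O)c1c(C)c(Cc2c(O)c(C)c(O)c(C(=O)CCC)c2O)c(OC)c(C)c1O | target

## Step count and least certain steps

Total step count: 12. Longest linear sequence: 12 steps (1 to 21).

**Step 7 (key step).** The conjugate addition may reverse faster than the ring closes, because the acceptor is substituted at both its α- and β-carbons. Base-induced deconjugation of the acceptor to its β,γ-isomer and self-condensation of the donor would then take over.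

Fallback: the same two ring bonds are made in the opposite order, so that the conjugate addition becomes intramolecular and runs onto an enone.
- It sets out from 11. LiOH in aqueous THF gives (E)-2-[2,4,6-tris(benzyloxy)-3-methylbenzyl]but-2-enoic acid F1.
- 1,1′-Carbonyldiimidazole and then MeNHOMe·HCl convert F1 into (E)-N-methoxy-N-methyl-2-[2,4,6-tris(benzyloxy)-3-methylbenzyl]but-2-enamide F2.
- The dianion of 12 (NaH, then n-BuLi, THF, 0 °C) is acylated by F2 at its ethyl-side carbon, which forms the C4–C5 bond and gives ethyl (E)-4-methyl-3,5-dioxo-6-[2,4,6-tris(benzyloxy)-3-methylbenzyl]oct-6-enoate F3.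
- Brief treatment of F3 with NaOEt in EtOH closes the ring by 6-endo-trig Michael addition of the ester-flanked carbanion to the enone (C1–C2 bond). The fallback comes back to the route at 14.

**Step 12.** With both rings as free phenols under AlCl3, the bridge may be cleaved or migrate after ipso protonation of the phloroglucinol ring. Acylation of the more hindered ring A position may also stop at the phenol ester, and prolonged exposure may remove the methyl ether.

Fallback: both acyl groups are introduced by organometallic chemistry before deprotection, without any Lewis acid.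
- It sets out from 18. NBS (2 equiv, CH2Cl2, −20 °C) brominates the one free carbon of each ring to give 2-bromo-5-methoxy-3,6-dimethyl-4-[2,4,6-tris(benzyloxy)-3-bromo-5-methylbenzyl]phenol F4.
- BnBr and K2CO3 in DMF protect the phenol as 1-(benzyloxy)-2-bromo-5-methoxy-3,6-dimethyl-4-[2,4,6-tris(benzyloxy)-3-bromo-5-methylbenzyl]benzene F5.
- Double bromine–lithium exchange (n-BuLi, THF, −78 °C) and acylation with N-methoxy-N-methylbutanamide give 1-{2-(benzyloxy)-4-methoxy-3,6-dimethyl-5-[2,4,6-tris(benzyloxy)-3-butanoyl-5-methylbenzyl]phenyl}butan-1-one F6.
- Hydrogenolysis of F6 (H2, Pd/C, EtOAc) comes back to the route at 21.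

**Step 8.** Electrophilic iodination may occur at the free position of ring B, which is a highly activated trialkoxyarene carbon. DMSO may also transfer oxygen to the iodinated β-keto ester carbon instead of HI being eliminated. Any iodine taken up by ring B would be removed again by the hydrogenolysis of step 11.

Fallback: dehydrogenation through a divalent palladium enolate and β-hydride elimination instead of halogenation. Pd(OCOCF3)2 (5 mol %), 2-(dimethylamino)pyridine, TsOH (catalytic) and O2 (1 atm) in DMSO at 80 °C would take 14 directly to 15. No electrophilic halogen is present and no new compound is made.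

**Step 2.** C-benzylation may occur at the unsubstituted ring carbon, and etherification of the two hydroxyls chelated to the aldehyde may stay incomplete.

Fallback: the order of etherification and formylation is reversed.
- It sets out from 1. Ac2O and pyridine give 2-methylbenzene-1,3,5-triyl triacetate F7.
- BnCl and NaH in DMF with slow addition of water cleave the acetates one at a time and benzylate each phenoxide as it forms. The phenoxide concentration stays low, which suppresses C-alkylation, and the product is 1,3,5-tris(benzyloxy)-2-methylbenzene F8.
- Vilsmeier–Haack formylation of F8 (POCl3, DMF) at either of its two equivalent free carbons proceeds through dimethyl{[2,4,6-tris(benzyloxy)-3-methylphenyl]methylidene}ammonium chloride F9. Hydrolysis of F9 comes back to the route at 4.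

## Further compounds

F1 | step 7 | (E)-2-[2,4,6-tris(benzyloxy)-3-methylbenzyl]but-2-enoic acid | C/C=C(\Cc1c(OCc2ccccc2)c(C)c(OCc2ccccc2)cc1OCc1ccccc1)C(=O)O
F2 | step 7 | (E)-N-methoxy-N-methyl-2-[2,4,6-tris(benzyloxy)-3-methylbenzyl]but-2-enamide | C/C=C(\Cc1c(OCc2ccccc2)c(C)c(OCc2ccccc2)cc1OCc1ccccc1)C(=O)N(C)OC
F3 | step 7 | ethyl (E)-4-methyl-3,5-dioxo-6-[2,4,6-tris(benzyloxy)-3-methylbenzyl]oct-6-enoate | C/C=C(\Cc1c(OCc2ccccc2)c(C)c(OCc2ccccc2)cc1OCc1ccccc1)C(=O)C(C)C(=O)CC(=O)OCC
F4 | step 12 | 2-bromo-5-methoxy-3,6-dimethyl-4-[2,4,6-tris(benzyloxy)-3-bromo-5-methylbenzyl]phenol | Cc1c(Br)c(O)c(C)c(OC)c1Cc1c(OCc2ccccc2)c(C)c(OCc2ccccc2)c(Br)c1OCc1ccccc1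
F5 | step 12 | 1-(benzyloxy)-2-bromo-5-methoxy-3,6-dimethyl-4-[2,4,6-tris(benzyloxy)-3-bromo-5-methylbenzyl]benzene | Cc1c(Br)c(OCc2ccccc2)c(C)c(OC)c1Cc1c(OCc2ccccc2)c(C)c(OCc2ccccc2)c(Br)c1OCc1ccccc1
F6 | step 12 | 1-{2-(benzyloxy)-4-methoxy-3,6-dimethyl-5-[2,4,6-tris(benzyloxy)-3-butanoyl-5-methylbenzyl]phenyl}butan-1-one | CCCC(=O)c1c(C)c(Cc2c(OCc3ccccc3)c(C)c(OCc3ccccc3)c(C(=O)CCC)c2OCc2ccccc2)c(OC)c(C)c1OCc1ccccc1
F0 | step 8 | none | none
F7 | step 2 | 2-methylbenzene-1,3,5-triyl triacetate | CC(=O)Oc1cc(OC(C)=O)c(C)c(OC(C)=O)c1
F8 | step 2 | 1,3,5-tris(benzyloxy)-2-methylbenzene | Cc1c(OCc2ccccc2)cc(OCc2ccccc2)cc1OCc1ccccc1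
F9 | step 2 | dimethyl{[2,4,6-tris(benzyloxy)-3-methylphenyl]methylidene}ammonium chloride | C[N+](C)=Cc1c(OCc2ccccc2)c(C)c(OCc2ccccc2)cc1OCc1ccccc1.[Cl-]
A1 | alternative 1 | [2,4-dimethoxy-3-methyl-6-(phenylsulfonylmethyl)phenyl][2,4,6-tris(benzyloxy)-3-methylphenyl]methanone | COc1cc(CS(=O)(=O)c2ccccc2)c(C(=O)c2c(OCc3ccccc3)c(C)c(OCc3ccccc3)cc2OCc2ccccc2)c(OC)c1C
A2 | alternative 1 | 3,5-dimethoxy-4-methylbenzyne (1,2-didehydro-3,5-dimethoxy-4-methylbenzene) | COC1=CC#CC(OC)=C1C
A3 | alternative 1 | 2-(phenylsulfonyl)-1-[2,4,6-tris(benzyloxy)-3-methylphenyl]ethan-1-one | O=C(CS(=O)(=O)c1ccccc1)c1c(OCc2ccccc2)c(C)c(OCc2ccccc2)cc1OCc1ccccc1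
A4 | alternative 2 | 3-ethoxy-2-(2,4-dimethoxy-3,6-dimethylbenzyl)-6-methyl-5-(triisopropylsiloxy)phenol | CCOc1cc(O[Si](C(C)C)(C(C)C)C(C)C)c(C)c(O)c1Cc1c(C)cc(OC)c(C)c1OC
A5 | alternative 2 | 4-(2,4-dimethoxy-3,6-dimethylbenzyl)-3-ethoxycyclobut-2-en-1-one | CCOC1=CC(=O)C1Cc1c(C)cc(OC)c(C)c1OC
A6 | alternative 2 | 1-(triisopropylsiloxy)prop-1-yne | CC#CO[Si](C(C)C)(C(C)C)C(C)C
A7 | alternative 3 | 1-{2-hydroxy-4-methoxy-3,6-dimethyl-5-[2,4,6-tris(benzyloxy)-3-methylbenzyl]phenyl}butan-1-one | CCCC(=O)c1c(C)c(Cc2c(OCc3ccccc3)c(C)c(OCc3ccccc3)cc2OCc2ccccc2)c(OC)c(C)c1O
A8 | alternative 3 | [1,3-dimethoxy-2-methyl-5-(2,4,6-tris(benzyloxy)-3-methylphenyl)penta-1,3-dien-1-yl]oxy-trimethylsilane (alkene geometry not defined) | COC(O[Si](C)(C)C)=C(C)C(OC)=CCc1c(OCc2ccccc2)c(C)c(OCc2ccccc2)cc1OCc1ccccc1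
A9 | alternative 3 | hept-2-yn-4-one | CC#CC(=O)CCC
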